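## Structural features

The target is a 1,2,3,4-tetrahydroisoquinoline: a benzene ring (C4a, C5, C6, C7, C8, C8a) fused to a piperidine ring (C1, N2, C3, C4). C5 is bonded to C1' of a 4,5-dimethoxy-7-methylnaphthalene. The benzene ring carries methoxy groups at C6 and C8 with C7–H between them, so it is a resorcinol diether with carbon substituents on the three remaining positions. The only stereocenter is C3 (S), which bears the methyl group and sits between N2 and the C4 methylene; C1 is an unsubstituted benzylic CH2, so no second center stands next to it. The C5–C1' bond is flanked by the C6 methoxy group and the C4 methylene on one side and by C2'–H and the peri C8'–H on the other, so rotation about it is hindered. Sensitive groups are the free secondary benzylic amine and the two electron-rich arenes, which argues for unmasking nitrogen last. The real difficulty is to form the crowded C5–C1' bond and at the same time place the two oxygens meta to each other with the correct neighbours, without disturbing C3. The key step uses exactly this ring: C8, C8a, C4a and C5 can come from a cyclobutenone that already carries the naphthyl group and the piperidine ring, and C6–C7 from an alkoxyalkyne.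

## Logic of the disconnections

**32 from 31.** The N–S bond is cut last. The sulfonyl group activates the three-membered ring, acidifies N–H for the conjugate addition, and is inert to amide activation and to heat. The forward step must cleave a dialkyl arenesulfonamide without touching four aryl methyl ethers.

**31 from 30.** The O–CH3 bond at C8 is cut. This exposes the phenol that the annulation delivers directly. The forward step is a plain O-alkylation.

**30 from 22 and 25.** Three bonds of the benzene ring are cut: C7–C8, C5–C6 and C8–C8a. The hindered C5–C1' bond then no longer has to be made on an arene; in 22 it is an ordinary bond from the naphthalene to an sp2 carbon of a four-membered enone. The resorcinol pattern, the C7–H and the position of the naphthyl group all follow from the connectivity of 22 and the polarity of 25. The forward step needs ring opening of 22, regioselective capture of the ketene by 25 and 6π closure onto the ring alkene to outrun ketene dimerization and loss of volatile 25.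

**25 from 23.** Two eliminations are traced back to a stable acetal, because 25 is volatile and must be made fresh.

**22 from 11 and 19 (through 21).** The bond between C7 of the bicycle and C1' is cut. The naphthyl group is deliberately not carried on the alkyne into the four-ring closure. In a tethered keteniminium–alkyne closure the iminium carbon must bond to the alkyne carbon remote from the tether. An electron-rich aryl group on that carbon polarizes the alkyne the opposite way, so tether and electronics would disagree. Coupling after ring formation removes this conflict and joins two arms of similar length. The forward coupling must run below the ring-opening temperature of the strained enone and without strong nucleophiles.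

**11 from 9.** The C7–Br bond is cut. The forward step is an α-halogenation of an enone whose β-carbon is fully substituted, so the handle can only enter at C7.

**9 from 6.** The bonds C7–C8 and C1–C6 of the bicycle are cut ([2+2]). This reduces the bicycle to an open-chain amide with a terminal alkyne, for which the polarity of the alkyne and the tether demand the same regiochemistry. The forward step must close a six-membered ring and tolerate the β-sulfonamido group.

**6 from 4 and 5.** The N–CH2 bond is cut (conjugate addition). The forward step needs only catalytic base.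

**4 from 3.** The bond between the propargylic CH2 and the alkyne carbon is cut. The forward step is an acetylide opening that must occur at the unsubstituted ring carbon, so that C3 of the target is never a reacting center.

**3 from 1.** The N–S bond and the N–CH2 ring bond are cut, back to the chiral-pool amino alcohol that supplies C3, its methyl group, C4 and N2.

**19 from 18.** The O–CH3 bond at the peri oxygen is cut.

**18 from 16.** The bond to the ester carbon is cut. The ester is only the activating group of the annulation and is removed by decarboxylation.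

**16 from 13 and 14.** The bonds C3–C4 and C1–C2 of the new naphthalene ring are cut (conjugate addition, then acylation). The forward step builds the methyl-bearing ring on a benzoate that already carries the bromine.

**13 from 12.** The C–Br bond is cut. Bromination para to the methoxy group on the monocyclic stage fixes the future C1' handle unambiguously, which bromination of the finished naphthalene would not guarantee.

## Other disconnections considered

**Alternative 1:** The cut is through C1'–C2' and C3'–C4' of the naphthalene ring that bears the isoquinoline. In the forward direction, the diaryl ketone A1 would be irradiated with Ti(OiPr)4 to give a hydroxy-o-quinodimethane. This would add phenyl vinyl sulfone A2 to give the tetralol A3, which must then lose water and the sulfinate to become the naphthalene.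
- In its favour: the C5–C1' bond is made as an aryl–carbonyl bond, so no hindered cross-coupling is needed, and the three transient centers of A3 are all destroyed on aromatization.
- Against it here: A1 is ortho-substituted on both aryl groups and strongly twisted, so hydrogen abstraction from the methoxymethyl group has to compete with unproductive decay. A1 also needs a regioselective C5 acylation of a finished tetrahydroisoquinoline plus a separately made tetrasubstituted benzoic acid. Two eliminations follow the key step, one of them under conditions that threaten the Boc group.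
- Structure: equal to the chosen plan, since both create the axis only on aromatization and leave C3 alone.
- Mechanism: a photochemical step on a crowded ketone is harder to predict than a thermal pericyclic cascade. The intermediates of this alternative are, however, more robust than a cyclobutenone, and on that point it is the better.
- Step economy: the alternative is expected to be longer.

**Alternative 2:** The cut is through C4a–C5 and C8–C8a. The diene A4 and the alkynoate A5 would combine in a Diels–Alder reaction and lose methanol to give the salicylate A6.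
- In its favour: diene and dienophile are polarized in the same sense, and the naphthyl group arrives on a diene terminus rather than by coupling. The oxygen pattern comes out as 6-methoxy-8-hydroxy, exactly as in the chosen plan, so on these points the two are equal.
- Against it here: the bulky aryl group on the reacting diene terminus should slow the cycloaddition, and the silyl ketene acetal is moisture-sensitive. The piperidine ring is not yet closed: the ester at C8a must be reduced, activated and joined to nitrogen after Boc removal.
- Structure: the chosen plan delivers the complete ring system in the key step, while A6 still has C1 at the wrong oxidation level.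
- Mechanism: a single intermolecular [4+2] step is at least the equal of the four-stage ketene cascade in predictability.
- Step economy: the alternative needs several more operations after its key step and a multistep synthesis of A4.

**Alternative 3:** The cut is through C4–C4a, C8a–C1 and C1–N. A Catellani-type reaction (Pd(OAc)2) would join 1-iodo-2,4-dimethoxybenzene A7, the aziridine 3 of the present route and carbon monoxide A8 to give the lactam A9.
- In its favour: three simple components give the isoquinolinone in one step, C3 comes from the same chiral pool, and the ortho methoxy group blocks double alkylation.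
- Against it here: A9 has hydrogen at C5, so the crowded C5–C1' bond would still have to be made by regioselective halogenation (C5 against C7) and a hindered cross-coupling. This is the operation the chosen plan avoids. The N-sulfonyl lactam must also be reduced to the amine without ring opening.
- Structure: the alternative assembles the heterocycle more directly, but leaves the biaryl bond and the axis to a late coupling.
- Mechanism: the organometallic relay has more competing pathways than the pericyclic cascade. The late coupling is a well-understood reaction type for this substitution pattern, so the alternative is a serious competitor.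
- Step economy: the alternative is the better, being several steps shorter overall.

Key step: step 12

Assumption: the structure defines only C3; the hindered C5–C1' axis carries no descriptor, so the route fixes C3 as (S) and treats the two rotamers about this bond as one compound.

## Route

Step 1
Reactants: 1 L-alaninol
Product: 3 (S)-2-methyl-1-tosylaziridine, via N,O-ditosyl-L-alaninol 2 (not isolated)
Conditions: TsCl (2.2 equiv), KOH, H2O/CH2Cl2, 0 °C to rt
Reagents that add atoms: p-toluenesulfonyl chloride, Cc1ccc(S(=O)(=O)Cl)cc1
Why: One-pot N,O-bis-sulfonylation and base-induced ring closure of a 1,2-amino alcohol (intramolecular SN2 at the primary carbon); the stereocenter is not a reacting center, so (S) is carried over from 1.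

Step 2
Reactants: 3 (S)-2-methyl-1-tosylaziridine
Product: 4 (S)-4-methyl-N-(pent-4-yn-2-yl)benzenesulfonamide
Conditions: LiC≡CH·H2NCH2CH2NH2 (3 equiv), DMSO, rt; aq. NH4Cl
Reagents that add atoms: lithium acetylide–ethylenediamine complex, [Li+].[C-]#C.NCCN
Why: SN2 ring opening of an N-sulfonyl aziridine by an acetylide at the unsubstituted CH2 carbon, directed there by sterics; the methyl-bearing center is untouched and stays (S).

Step 3
Reactants: 4 (S)-4-methyl-N-(pent-4-yn-2-yl)benzenesulfonamide; 5 N,N-dimethylacrylamide
Product: 6 (S)-N,N-dimethyl-3-[N-(pent-4-yn-2-yl)-4-methylphenylsulfonamido]propanamide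
Conditions: 5 (3 equiv), DBU (0.3 equiv), MeCN, 60 °C
Reagents that add atoms: none
Why: Base-catalyzed aza-Michael addition of the acidic sulfonamide N–H to the acrylamide; it installs the three-carbon amide arm and leaves a fully substituted, non-nucleophilic nitrogen for the amide activation that follows.

Step 4
Reactants: 6 (S)-N,N-dimethyl-3-[N-(pent-4-yn-2-yl)-4-methylphenylsulfonamido]propanamide
Product: 9 (4S)-4-methyl-3-tosyl-3-azabicyclo[4.2.0]oct-6-en-8-one, via keteniminium triflate 7 (not isolated), via cyclobuteniminium triflate 8 (not isolated)
Conditions: Tf2O (1.2 equiv), 2,4,6-collidine (1.5 equiv), CH2Cl2 (0.03 M), −20 °C to 40 °C; then sat. aq. NaHCO3, rt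
Reagents that add atoms: water, O
Why: Keteniminium–alkyne [2+2] cycloaddition (Ghosez type), then hydrolysis of the cyclobuteniminium salt; the electrophilic iminium carbon bonds to the terminal alkyne carbon and the charge developing on the internal carbon is captured by the α-carbon in a six-membered ring, so tether and polarity agree. The ring-fusion center C1 forms without control (it is erased in step 12) and C4 is not involved.

Step 5
Reactants: 9 (4S)-4-methyl-3-tosyl-3-azabicyclo[4.2.0]oct-6-en-8-one
Product: 11 (4S)-7-bromo-4-methyl-3-tosyl-3-azabicyclo[4.2.0]oct-6-en-8-one, via dibromo ketone 10 (not isolated)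
Conditions: Br2 (1.05 equiv), CH2Cl2, −78 °C; then Et3N (1.5 equiv), −78 °C to 0 °C
Reagents that add atoms: bromine, BrBr
Why: α-Bromination of an enone by addition of Br2 and dehydrobromination (E1cB); the α-bromo C7–H is the more acidic and less hindered of the two α-hydrogens, so elimination should restore the C6=C7 bond with bromine on C7.

Step 6
Reactants: 12 methyl 2-methoxy-6-methylbenzoate
Product: 13 methyl 3-bromo-6-methoxy-2-methylbenzoate
Conditions: NBS (1.05 equiv), MeCN, rt
Reagents that add atoms: N-bromosuccinimide, O=C1CCC(=O)N1Br
Why: Electrophilic aromatic bromination para to the methoxy group (ortho to methyl, meta to the ester), the most activated position; this bromine later becomes the coupling handle at C1' of the naphthalene.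

Step 7
Reactants: 13 methyl 3-bromo-6-methoxy-2-methylbenzoate; 14 methyl (E)-3-methoxybut-2-enoate
Product: 16 methyl 5-bromo-1-hydroxy-8-methoxy-3-methyl-2-naphthoate, via lithiated toluate 15 (not isolated)
Conditions: LiN(iPr)2 (2.2 equiv), THF, −78 °C; then 14, −78 °C to rt; aq. NH4Cl
Reagents that add atoms: none
Why: Staunton–Weinreb annulation: lateral lithiation of the ortho-toluate, conjugate addition to the β-methoxy enoate, Dieckmann closure onto the aryl ester and loss of methanol give the naphthol directly; the bromine fixed in step 6 ends at C5, so no regiochemical question arises on the naphthalene.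

Step 8
Reactants: 16 methyl 5-bromo-1-hydroxy-8-methoxy-3-methyl-2-naphthoate
Product: 18 5-bromo-8-methoxy-3-methylnaphthalen-1-ol, via hydroxynaphthoic acid 17 (not isolated)
Conditions: NaOH, aq. EtOH, reflux; then HCl (pH 1), 1,4-dioxane/H2O, 100 °C
Reagents that add atoms: none
Why: Saponification and protodecarboxylation of an ortho-hydroxy aryl carboxylic acid; ipso protonation through the keto tautomer is eased by the electron-rich naphthol and by the two groups flanking the carboxyl.

Step 9
Reactants: 18 5-bromo-8-methoxy-3-methylnaphthalen-1-ol
Product: 19 1-bromo-4,5-dimethoxy-7-methylnaphthalene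
Conditions: MeI, K2CO3, DMF, 40 °C
Reagents that add atoms: iodomethane, CI
Why: Williamson O-methylation of the naphthol; the aryl bromide is inert.

Step 10
Reactants: 19 1-bromo-4,5-dimethoxy-7-methylnaphthalene; 11 (4S)-7-bromo-4-methyl-3-tosyl-3-azabicyclo[4.2.0]oct-6-en-8-one
Product: 22 (4S)-7-(4,5-dimethoxy-7-methylnaphthalen-1-yl)-4-methyl-3-tosyl-3-azabicyclo[4.2.0]oct-6-en-8-one, via naphthyllithium 20 (not isolated), via naphthylzinc chloride 21 (not isolated)
Conditions: 19, n-BuLi, THF, −78 °C; ZnCl2, −78 °C to rt; then 11, Pd2(dba)3 (2.5 mol %), SPhos (10 mol %), THF, rt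
Reagents that add atoms: none
Why: Negishi coupling: bromine–lithium exchange and transmetalation to zinc give a non-basic aryl nucleophile that does not add to the ketone; oxidative addition of the α-bromo enone to zerovalent palladium, transmetalation and reductive elimination form the C7–C1' bond at room temperature, below the ring-opening temperature of the cyclobutenone.

Step 11
Reactants: 23 chloroacetaldehyde dimethyl acetal
Product: 25 methoxyacetylene, via sodium methoxyacetylide 24 (not isolated)
Conditions: NaNH2 (3.3 equiv), liquid NH3, −33 °C; cold aq. NaCl quench; distilled into cold toluene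
Reagents that add atoms: none
Why: Two base-induced eliminations (methanol, then HCl) give the sodium acetylide of the ynol ether, which is protonated on quench; the volatile product is kept cold in toluene and used at once.

Step 12
Reactants: 22 (4S)-7-(4,5-dimethoxy-7-methylnaphthalen-1-yl)-4-methyl-3-tosyl-3-azabicyclo[4.2.0]oct-6-en-8-one; 25 methoxyacetylene
Product: 30 (S)-5-(4,5-dimethoxy-7-methylnaphthalen-1-yl)-6-methoxy-3-methyl-2-tosyl-1,2,3,4-tetrahydroisoquinolin-8-ol, via vinylketene 26 (not isolated), via cyclobutenone adduct 27 (not isolated), via dienylketene 28 (not isolated), via cyclohexadienone 29 (not isolated)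
Conditions: 25 (4 equiv), toluene, sealed tube, 80 °C then 120 °C
Reagents that add atoms: none
Why: This is a Danheiser benzannulation, the thermal reaction of a cyclobutenone with an alkoxyalkyne to give a resorcinol monoether. Heating opens 22 by a 4π electrocyclic reaction at the C1–C8 bond to vinylketene 26, whose alkene is held cis inside the tetrahydropyridine ring, so the ring-fusion center disappears. The ketene C=C of 26 and 25 then undergo a [2+2] cycloaddition in which the oxygen-polarized, nucleophilic CH carbon of 25 bonds to the electrophilic ketene carbonyl carbon (C7–C8) and the methoxy-bearing carbon to the naphthyl-bearing carbon (C5–C6), giving 27. Adduct 27 opens reversibly (4π) to dienylketene 28, and the rotamer with the ring alkene turned toward the ketene closes the one new ring by a thermal 6π electrocyclization (C8–C8a) to 29, which tautomerizes to phenol 30. No stereocenter is created: the quaternary carbon of 27 and C8a of 29 are transient, C3 lies outside the reacting π system, and the C5–C1' axis forms without control. The step needs the regiochemistry of the ketene–alkyne addition, which the polarization of the ynol ether secures. It also needs inward rotation of the alkenyl rather than the naphthyl group, which is favoured because closure onto the alkene leaves the naphthalene aromatic while the opening of 27 is reversible. An excess of 25 in a closed vessel keeps the ketene trapped before it can dimerize.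

Step 13
Reactants: 30 (S)-5-(4,5-dimethoxy-7-methylnaphthalen-1-yl)-6-methoxy-3-methyl-2-tosyl-1,2,3,4-tetrahydroisoquinolin-8-ol
Product: 31 (S)-5-(4,5-dimethoxy-7-methylnaphthalen-1-yl)-6,8-dimethoxy-3-methyl-2-tosyl-1,2,3,4-tetrahydroisoquinoline
Conditions: MeI, K2CO3, acetone, reflux
Reagents that add atoms: iodomethane, CI
Why: Williamson ether synthesis on the C8 phenol; sulfonamide and aryl ethers are inert.

Step 14
Reactants: 31 (S)-5-(4,5-dimethoxy-7-methylnaphthalen-1-yl)-6,8-dimethoxy-3-methyl-2-tosyl-1,2,3,4-tetrahydroisoquinoline
Product: 32 (S)-5-(4,5-dimethoxy-7-methylnaphthalen-1-yl)-6,8-dimethoxy-3-methyl-1,2,3,4-tetrahydroisoquinoline (CNP0236045.1)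
Conditions: Mg turnings (excess), MeOH, sonication, rt to 40 °C
Reagents that add atoms: none
Why: Single-electron (dissolving-metal) cleavage of the arenesulfonamide N–S bond by Mg in methanol; the aryl methyl ethers, the naphthalene and C3 are not affected.

## Compound list

1 | L-alaninol, (S)-2-aminopropan-1-ol | C[C@H](N)CO | starting material
2 | N,O-ditosyl-L-alaninol, (S)-2-(4-methylphenylsulfonamido)propyl 4-methylbenzenesulfonate | C[C@H](NS(=O)(=O)c1ccc(C)cc1)COS(=O)(=O)c1ccc(C)cc1 | intermediate
3 | (S)-2-methyl-1-tosylaziridine | C[C@H]1CN1S(=O)(=O)c1ccc(C)cc1 | intermediate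
4 | (S)-4-methyl-N-(pent-4-yn-2-yl)benzenesulfonamide | C[C@H](NS(=O)(=O)c1ccc(C)cc1)CC#C | intermediate
5 | N,N-dimethylacrylamide | C=CC(=O)N(C)C | starting material
6 | (S)-N,N-dimethyl-3-[N-(pent-4-yn-2-yl)-4-methylphenylsulfonamido]propanamide | C[C@H](N(CCC(=O)N(C)C)S(=O)(=O)c1ccc(C)cc1)CC#C | intermediate
7 | keteniminium triflate derived from 6 | C[C@H](N(CC=C=[N+](C)C)S(=O)(=O)c1ccc(C)cc1)CC#C.[O-]S(=O)(=O)C(F)(F)F | intermediate
8 | cyclobuteniminium triflate, N,N-dimethyl iminium of 9 (both C1 epimers) | C[N+](C)=C1C=C2C[C@H](C)N(S(=O)(=O)c3ccc(C)cc3)CC12.[O-]S(=O)(=O)C(F)(F)F | intermediate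
9 | (4S)-4-methyl-3-tosyl-3-azabicyclo[4.2.0]oct-6-en-8-one (both C1 epimers) | O=C1C=C2C[C@H](C)N(S(=O)(=O)c3ccc(C)cc3)CC12 | intermediate
10 | (4S)-6,7-dibromo-4-methyl-3-tosyl-3-azabicyclo[4.2.0]octan-8-one (diastereomer mixture) | O=C1C(Br)C2(Br)C[C@H](C)N(S(=O)(=O)c3ccc(C)cc3)CC12 | intermediate
11 | (4S)-7-bromo-4-methyl-3-tosyl-3-azabicyclo[4.2.0]oct-6-en-8-one (both C1 epimers) | O=C1C(Br)=C2C[C@H](C)N(S(=O)(=O)c3ccc(C)cc3)CC12 | intermediate
12 | methyl 2-methoxy-6-methylbenzoate | COC(=O)c1c(C)cccc1OC | starting material
13 | methyl 3-bromo-6-methoxy-2-methylbenzoate | COC(=O)c1c(C)c(Br)ccc1OC | intermediate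
14 | methyl (E)-3-methoxybut-2-enoate | CO/C(C)=C/C(=O)OC | starting material
15 | methyl 3-bromo-2-(lithiomethyl)-6-methoxybenzoate | [Li]Cc1c(Br)ccc(OC)c1C(=O)OC | intermediate
16 | methyl 5-bromo-1-hydroxy-8-methoxy-3-methyl-2-naphthoate | COC(=O)c1c(C)cc2c(Br)ccc(OC)c2c1O | intermediate
17 | 5-bromo-1-hydroxy-8-methoxy-3-methyl-2-naphthoic acid | OC(=O)c1c(C)cc2c(Br)ccc(OC)c2c1O | intermediate
18 | 5-bromo-8-methoxy-3-methylnaphthalen-1-ol | Oc1cc(C)cc2c(Br)ccc(OC)c12 | intermediate
19 | 1-bromo-4,5-dimethoxy-7-methylnaphthalene | COc1ccc(Br)c2cc(C)cc(OC)c12 | intermediate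
20 | (4,5-dimethoxy-7-methylnaphthalen-1-yl)lithium | [Li]c1ccc(OC)c2c(OC)cc(C)cc12 | intermediate
21 | (4,5-dimethoxy-7-methylnaphthalen-1-yl)zinc chloride | Cl[Zn]c1ccc(OC)c2c(OC)cc(C)cc12 | intermediate
22 | (4S)-7-(4,5-dimethoxy-7-methylnaphthalen-1-yl)-4-methyl-3-tosyl-3-azabicyclo[4.2.0]oct-6-en-8-one (both C1 epimers) | COc1ccc(C2=C3C[C@H](C)N(S(=O)(=O)c4ccc(C)cc4)CC3C2=O)c2cc(C)cc(OC)c12 | intermediate
23 | chloroacetaldehyde dimethyl acetal, 2-chloro-1,1-dimethoxyethane | COC(CCl)OC | starting material
24 | sodium methoxyacetylide | [Na+].[C-]#COC | intermediate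
25 | methoxyacetylene | COC#C | intermediate
26 | vinylketene, 2-(4,5-dimethoxy-7-methylnaphthalen-1-yl)-2-[(S)-2-methyl-1-tosyl-1,2,3,6-tetrahydropyridin-4-yl]ethenone | O=C=C(c1ccc(OC)c2c(OC)cc(C)cc12)C1=CCN(S(=O)(=O)c2ccc(C)cc2)[C@@H](C)C1 | intermediate
27 | cyclobutenone adduct, 4-(4,5-dimethoxy-7-methylnaphthalen-1-yl)-3-methoxy-4-[(S)-2-methyl-1-tosyl-1,2,3,6-tetrahydropyridin-4-yl]cyclobut-2-en-1-one (both C4 epimers) | O=C1C=C(OC)C1(c1ccc(OC)c2c(OC)cc(C)cc12)C1=CCN(S(=O)(=O)c2ccc(C)cc2)[C@@H](C)C1 | intermediate
28 | dienylketene, 4-(4,5-dimethoxy-7-methylnaphthalen-1-yl)-3-methoxy-4-[(S)-2-methyl-1-tosyl-1,2,3,6-tetrahydropyridin-4-yl]buta-1,3-dien-1-one | O=C=CC(OC)=C(c1ccc(OC)c2c(OC)cc(C)cc12)C1=CCN(S(=O)(=O)c2ccc(C)cc2)[C@@H](C)C1 | intermediate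
29 | cyclohexadienone, (3S)-5-(4,5-dimethoxy-7-methylnaphthalen-1-yl)-6-methoxy-3-methyl-2-tosyl-2,3,4,8a-tetrahydroisoquinolin-8(1H)-one (both C8a epimers) | O=C1C=C(OC)C(c2ccc(OC)c3c(OC)cc(C)cc23)=C2C[C@H](C)N(S(=O)(=O)c3ccc(C)cc3)CC12 | intermediate
30 | (S)-5-(4,5-dimethoxy-7-methylnaphthalen-1-yl)-6-methoxy-3-methyl-2-tosyl-1,2,3,4-tetrahydroisoquinolin-8-ol | Oc1cc(OC)c(-c2ccc(OC)c3c(OC)cc(C)cc23)c2c1CN(S(=O)(=O)c1ccc(C)cc1)[C@@H](C)C2 | intermediate
31 | (S)-5-(4,5-dimethoxy-7-methylnaphthalen-1-yl)-6,8-dimethoxy-3-methyl-2-tosyl-1,2,3,4-tetrahydroisoquinoline | COc1cc(OC)c(-c2ccc(OC)c3c(OC)cc(C)cc23)c2c1CN(S(=O)(=O)c1ccc(C)cc1)[C@@H](C)C2 | intermediate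
32 | (S)-5-(4,5-dimethoxy-7-methylnaphthalen-1-yl)-6,8-dimethoxy-3-methyl-1,2,3,4-tetrahydroisoquinoline | COc1cc(OC)c(-c2ccc(OC)c3c(OC)cc(C)cc23)c2c1CN[C@@H](C)C2 | target

## Step count and risks

Total step count: 14. Longest linear sequence: 9 steps (steps 1–5, 10, 12, 13, 14, from 1 to 32). The naphthalene arm (steps 6–9) and the ynol ether (step 11) are side branches.

**Step 12 (key step).** The most likely failure is slow addition of 25 to the ketene, because the naphthyl group sits on the ketene carbon that must become quaternary. This would leave time for ketene dimerization, loss or polymerization of the volatile ynol ether, and ring opening of the adduct with the naphthyl group turned inward.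
- Fallback: set out from 11 and run the benzannulation with the small bromine in place of the naphthyl group. Heating 11 with 25 should give (S)-5-bromo-6-methoxy-3-methyl-2-tosyl-1,2,3,4-tetrahydroisoquinolin-8-ol F1. Methylation as in step 13 would give (S)-5-bromo-6,8-dimethoxy-3-methyl-2-tosyl-1,2,3,4-tetrahydroisoquinoline F2. Negishi coupling of F2 with 21 (Pd2(dba)3, SPhos, THF, 60 °C) returns to the route at 31. The cost is that the crowded C5–C1' bond is then made on the arene.

**Step 4.** Ring closure onto the unactivated terminal alkyne in a six-membered transition state may be slow. Intermolecular reaction of the keteniminium ion or loss of the β-sulfonamide by elimination could then take over.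
- Fallback: set out from 3 with a silyl alkyne, whose silicon stabilizes the positive charge developing on the internal carbon. Opening of 3 with LiC≡CSiMe3 would give (S)-4-methyl-N-[5-(trimethylsilyl)pent-4-yn-2-yl]benzenesulfonamide F3. Addition to 5 would give (S)-N,N-dimethyl-3-{N-[5-(trimethylsilyl)pent-4-yn-2-yl]-4-methylphenylsulfonamido}propanamide F4. The activation of step 4 would give (4S)-4-methyl-3-tosyl-7-(trimethylsilyl)-3-azabicyclo[4.2.0]oct-6-en-8-one F5. Ipso-iododesilylation with ICl would give (4S)-7-iodo-4-methyl-3-tosyl-3-azabicyclo[4.2.0]oct-6-en-8-one F6. Coupling of F6 with 21 under the conditions of step 10 returns to the route at 22.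

**Step 5.** Dehydrobromination may proceed toward the ring-fusion carbon instead of C7, or the strained ring may be opened by bromide or amine.
- Fallback: set out from 9 and postpone the halogen to the arene stage. Benzannulation of 9 with 25 should give (S)-6-methoxy-3-methyl-2-tosyl-1,2,3,4-tetrahydroisoquinolin-8-ol F7. O-Methylation would give (S)-6,8-dimethoxy-3-methyl-2-tosyl-1,2,3,4-tetrahydroisoquinoline F8. Iodination with N-iodosuccinimide para to the C8 methoxy group would give (S)-5-iodo-6,8-dimethoxy-3-methyl-2-tosyl-1,2,3,4-tetrahydroisoquinoline F9. Negishi coupling of F9 with 21 returns to the route at 31.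

**Step 10.** The cyclobutenone may not survive the organometallic medium: attack at the carbonyl group, or ring opening before the coupling is complete.
- Fallback: set out from 19 and use an isolated, neutral organotin partner. Bromine–lithium exchange and quench with Bu3SnCl would give tributyl(4,5-dimethoxy-7-methylnaphthalen-1-yl)stannane F10. Stille coupling of F10 with 11 (Pd2(dba)3, tri(2-furyl)phosphine, CuI, DMF, rt) returns to the route at 22.

**Step 7.** Proton transfer from the γ-methyl group of 14 to the benzylic anion may win over conjugate addition, because the β-carbon of 14 is doubly substituted and deactivated by its methoxy group.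
- Fallback: set out from 13 and use the more electrophilic methyl crotonate in the same Michael–Dieckmann sequence. This should give methyl 5-bromo-1-hydroxy-8-methoxy-3-methyl-3,4-dihydronaphthalene-2-carboxylate F11. Dehydrogenation of F11 with DDQ in hot 1,4-dioxane returns to the route at 16.

**Step 14.** Electron transfer from the metal surface to a dialkyl sulfonamide may be incomplete, leaving the N–S bond intact.
- Fallback: set out from 31 and remove the group by elimination instead of reduction. KOtBu in DMSO at rt should remove the benzylic C1 proton and expel the sulfinate to give (S)-5-(4,5-dimethoxy-7-methylnaphthalen-1-yl)-6,8-dimethoxy-3-methyl-3,4-dihydroisoquinoline F12. Reduction of F12 with NaBH4 in MeOH returns to the route at 32. Contact with base must be short, so that C3 is not deprotonated through the imine.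

## Further compounds

F1 | step 12 | (S)-5-bromo-6-methoxy-3-methyl-2-tosyl-1,2,3,4-tetrahydroisoquinolin-8-ol | Oc1cc(OC)c(Br)c2c1CN(S(=O)(=O)c1ccc(C)cc1)[C@@H](C)C2
F2 | step 12 | (S)-5-bromo-6,8-dimethoxy-3-methyl-2-tosyl-1,2,3,4-tetrahydroisoquinoline | COc1cc(OC)c(Br)c2c1CN(S(=O)(=O)c1ccc(C)cc1)[C@@H](C)C2
F3 | step 4 | (S)-4-methyl-N-[5-(trimethylsilyl)pent-4-yn-2-yl]benzenesulfonamide | C[C@H](NS(=O)(=O)c1ccc(C)cc1)CC#C[Si](C)(C)C
F4 | step 4 | (S)-N,N-dimethyl-3-{N-[5-(trimethylsilyl)pent-4-yn-2-yl]-4-methylphenylsulfonamido}propanamide | C[C@H](N(CCC(=O)N(C)C)S(=O)(=O)c1ccc(C)cc1)CC#C[Si](C)(C)C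
F5 | step 4 | (4S)-4-methyl-3-tosyl-7-(trimethylsilyl)-3-azabicyclo[4.2.0]oct-6-en-8-one | O=C1C([Si](C)(C)C)=C2C[C@H](C)N(S(=O)(=O)c3ccc(C)cc3)CC12
F6 | step 4 | (4S)-7-iodo-4-methyl-3-tosyl-3-azabicyclo[4.2.0]oct-6-en-8-one | O=C1C(I)=C2C[C@H](C)N(S(=O)(=O)c3ccc(C)cc3)CC12
F7 | step 5 | (S)-6-methoxy-3-methyl-2-tosyl-1,2,3,4-tetrahydroisoquinolin-8-ol | Oc1cc(OC)cc2c1CN(S(=O)(=O)c1ccc(C)cc1)[C@@H](C)C2
F8 | step 5 | (S)-6,8-dimethoxy-3-methyl-2-tosyl-1,2,3,4-tetrahydroisoquinoline | COc1cc(OC)cc2c1CN(S(=O)(=O)c1ccc(C)cc1)[C@@H](C)C2
F9 | step 5 | (S)-5-iodo-6,8-dimethoxy-3-methyl-2-tosyl-1,2,3,4-tetrahydroisoquinoline | COc1cc(OC)c(I)c2c1CN(S(=O)(=O)c1ccc(C)cc1)[C@@H](C)C2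
F10 | step 10 | tributyl(4,5-dimethoxy-7-methylnaphthalen-1-yl)stannane | CCCC[Sn](CCCC)(CCCC)c1ccc(OC)c2c(OC)cc(C)cc12
F11 | step 7 | methyl 5-bromo-1-hydroxy-8-methoxy-3-methyl-3,4-dihydronaphthalene-2-carboxylate | COC(=O)C1=C(O)c2c(OC)ccc(Br)c2CC1C
F12 | step 14 | (S)-5-(4,5-dimethoxy-7-methylnaphthalen-1-yl)-6,8-dimethoxy-3-methyl-3,4-dihydroisoquinoline | COc1cc(OC)c(-c2ccc(OC)c3c(OC)cc(C)cc23)c2c1C=N[C@@H](C)C2
A1 | alternative 1 | tert-butyl (S)-5-[3-methoxy-2-(methoxymethyl)-5-methylbenzoyl]-6,8-dimethoxy-3-methyl-3,4-dihydroisoquinoline-2(1H)-carboxylate | COCc1c(OC)cc(C)cc1C(=O)c1c(OC)cc(OC)c2c1C[C@H](C)N(C(=O)OC(C)(C)C)C2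
A2 | alternative 1 | phenyl vinyl sulfone | C=CS(=O)(=O)c1ccccc1
A3 | alternative 1 | tert-butyl (3S)-5-[1-hydroxy-4,5-dimethoxy-7-methyl-2-(phenylsulfonyl)-1,2,3,4-tetrahydronaphthalen-1-yl]-6,8-dimethoxy-3-methyl-3,4-dihydroisoquinoline-2(1H)-carboxylate | COC1CC(S(=O)(=O)c2ccccc2)C(O)(c2c(OC)cc(OC)c3c2C[C@H](C)N(C(=O)OC(C)(C)C)C3)c2cc(C)cc(OC)c12
A4 | alternative 2 | {[4-(4,5-dimethoxy-7-methylnaphthalen-1-yl)-1,3-dimethoxybuta-1,3-dien-1-yl]oxy}trimethylsilane | COC(O[Si](C)(C)C)=CC(OC)=Cc1ccc(OC)c2c(OC)cc(C)cc12
A5 | alternative 2 | methyl (S)-5-[(tert-butoxycarbonyl)amino]hex-2-ynoate | COC(=O)C#CC[C@H](C)NC(=O)OC(C)(C)C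
A6 | alternative 2 | methyl 2-hydroxy-4-methoxy-5-(4,5-dimethoxy-7-methylnaphthalen-1-yl)-6-[(S)-2-(tert-butoxycarbonylamino)propyl]benzoate | COC(=O)c1c(O)cc(OC)c(-c2ccc(OC)c3c(OC)cc(C)cc23)c1C[C@H](C)NC(=O)OC(C)(C)C
A7 | alternative 3 | 1-iodo-2,4-dimethoxybenzene | COc1ccc(I)c(OC)c1
A8 | alternative 3 | carbon monoxide | [C-]#[O+]
A9 | alternative 3 | (S)-6,8-dimethoxy-3-methyl-2-tosyl-3,4-dihydroisoquinolin-1(2H)-one | COc1cc(OC)c2c(c1)C[C@H](C)N(S(=O)(=O)c1ccc(C)cc1)C2=O
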